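The readings were computed for an exercise, and the scatter is random.

If D has to go to Q rather than on to Z, I wanted to know how fast Q drains once it stands in the flask.

all flasks: L 0.35 mM

| flask | D | X | J | remark | time |
|---|---|---|---|---|---|
| beta | 0.069 M | 0.138 M | 1.7 mM | run made earlier |  |
| epsilon | 0.069 M | 0.138 M | 0.85 mM | run made earlier |  |
| zeta | 0.069 M | 0.138 M | 3.4 mM | run made earlier |  |
| winter | 0.069 M | 0.138 M | 1.7 mM | a single well-mixed tank run continuously and read at steady state, 3.0 d in it on average |  |
| dawn | 0.069 M | 0.138 M | 1.7 mM | a closed flask charged with all of it at once and left for 3.0 d | 3.0 d |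
| noon | 0.069 M | 0.138 M (fed, over 2.40 d) | 1.7 mM | all but X at the start; X goes in evenly over 2.40 d, the run ends at 3.0 d | 3.0 d |
| autumn | 0.069 M (fed, over 2.40 d) | 0.138 M | 1.7 mM | a stirred flask in which D is dosed at a steady rate over 2.40 d without added volume, worked up at 3.0 d | 3.0 d |

- beta (time / h: Q / %, Z / %, D / %): 5.00: 0, 0, 86; 15.0: 10, 3, 66; 30.0: 25, 4, 51; 40.0: 33, 6, 41
- epsilon (time / d: Q / %, Z / %, D / %): 0.417: 6, 2, 76; 1.04: 14, 0, 55; 2.08: 30, 8, 35; 3.00: 36, 13, 26
- zeta (time / d: Q / %, Z / %, D / %): 0.417: 8, 0, 76; 1.04: 32, 7, 50; 2.08: 46, 16, 28; 3.00: 53, 25, 18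

(scatter of a reading: 2 percentage points)

- order of the set-ups by the share of Q in all that became Q or Z, at the outlet or at the end, highest first (winter / dawn / noon / autumn)
- share of Q in all that became Q or Z, at the outlet or at the end, winter
- share of Q in all that became Q or Z, at the outlet or at the end, dawn
- share of Q in all that became Q or Z, at the outlet or at the end, noon
- share of Q in all that became Q or Z, at the outlet or at the end, autumn

- the stated concentrations are those of everything mixed, before any reaction; amounts are the same in each set-up
- the feed brings no volume worth counting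
- the earlier runs were made in a closed, stirred flask

I started from D, charged in a smaller amount than X. In the zeta run it left at 0.576 d⁻¹ of the charge at first, and the epsilon run read the same 76% at 0.417 d, with 4.00 times less J. Over the last interval of the zeta run D left at 0.109 d⁻¹, slower by a factor of 5.28. In that interval Z gained 0.0978 d⁻¹ and Q 0.0761 d⁻¹, and the zeta share of Q fell from 82.1% at 1.04 d to 67.9% at 3.00 d.

From those readings I took 0.209 d⁻¹ for the drain, the Z gained per day for each unit of Q standing, a pseudo-first-order constant. Z over Q is then the drain times the exposure, the days Q has stood, weighted by the amount standing, per unit of final Q. For the winter tank, with half the J of the zeta run, I assumed the same drain; the exposure there is the average stay, so I reckoned a share of 61.5%, above the forecast's 59%. I expected dosing to shorten exposure, but X was never varied, so I could not separate noon from autumn.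

The forecast said noon > autumn > dawn > winter, with 59%, 71%, 78% and 76% for winter, dawn, noon and autumn: “Both feeds delay Q formation”.

The flask gave autumn > noon > dawn > winter, with 58.0%, 68.2%, 74.6% and 78.2%, so autumn came first where the forecast had noon.

    Q + L ⇌ Z + L, rate k1*[L]*[Q] forward; the back reaction follows from the equilibrium constant (K = 10.8, k = 0.514 M⁻¹ min⁻¹)
    D + L ⇌ L + E (K = 1.50, k = 1.39 M⁻¹ min⁻¹)
    X + J + E → J + Q (k = 4.73 M⁻² min⁻¹)

At 3.00 d autumn held Z over Q of 0.278, which at my drain is an exposure of 1.33 d. The scheme makes the forward drain proportional to L, so for the neighbour flask, autumn with 8.7 × 10⁻⁵ M of L instead of 0.35 mM, I scaled the drain to 0.0520 d⁻¹ and assumed that exposure unchanged. That reckons a share of 93.5%. The neighbour flask gave 94.3%, with 16.4% of the D charged as Q and 75% of the D still there.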